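Readings and results come from a simulation with made-up constants.

A small charge of electrophile meets an equal charge of nucleophile and a surplus of free base, and I want to know what stands in the violet flask at 5.0 h.

all flasks: electrophile 0.050 M

| run | nucleophile | free base | remark | time |
|---|---|---|---|---|
| violet | 1 equiv | 2 equiv | the very flask that is asked about, followed so far |  |
| amber | 1 equiv | 1.3 equiv | run made earlier |  |
| flask | 1.00 equiv | 2.00 equiv |  | 5.0 h |

violet run (percent of the electrophile charged)

| time / min | electrophile / % | target / % |
|---|---|---|
| 5.00 | 51.4 | 42.4 |
| 10.0 | 42.7 | 49.2 |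
| 15.0 | 38.0 | 50.9 |
| 20.0 | 34.9 | 53.7 |
| 25.0 | 31.6 | 54.5 |
| 30.0 | 28.5 | 56.4 |
| 40.0 | 24.9 | 57.8 |

amber run (percent of the electrophile charged)

| time / h | electrophile / % | target / % |
|---|---|---|
| 0.500 | 29.5 | 54.4 |
| 1.00 | 19.9 | 60.8 |
| 1.50 | 13.9 | 65.1 |
| 2.00 | 9.3 | 68.3 |
| 2.50 | 6.5 | 71.1 |
| 3.00 | 4.3 | 72.5 |
| 4.00 | 1.8 | 75.1 |

(scatter of a reading: 0.5 percentage points)

- the earlier runs do not show how much of nucleophile is bound; that part of a forecast is a guess

* part of the electrophile that has reacted at 5.0 h
* share of the unused nucleophile that is free and not bound as protonated nucleophile, at 5.0 h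

A rate constant tells how fast two partners meet, so I read two from the runs. In a step between two partners with equal charges, the inverse of c(electrophile) rises in a straight line, so I treat the start of the violet run as such a step, and its first reading gives a burst constant, reckoned on the charge:

k(burst) = 11.3 h⁻¹

Later the amber electrophile falls in a pseudo-first-order tail, which I read from its second reading to its last:

k(tail) = 0.801 h⁻¹

The burst is far faster than the tail, and I read this as nucleophile that is unused but mostly held as protonated nucleophile. The ratio of the two constants, one from each run, is then my estimate of the free charge, the part of the charged nucleophile that is free during the tail: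

free charge = k(tail)/k(burst) = 7.06%

Running the amber tail constant on from the last violet reading, I reckon 99.2% reacted. Amber's last target reading leaves 24.9% of the nucleophile unused, so my guess for the free share is:

free charge / unused = 28.4%

The forecast gives 98.9% and 10%, reading that “most of the nucleophile soon becomes protonated”. Its conversion lies close to mine, but its free share lies lower.

The flask gives 99.8% reacted and a free share of 44.9%, which had stood at 20.2% at 2.50 h. Over the 21.7% of nucleophile unused at 5.00 h, the free charge gives 32.5%, still under the flask's share.

    2 electrophile → self-condensation product (k = 0.00418 M⁻¹ s⁻¹)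
    electrophile + nucleophile → acid set free + target (k = 0.0961 M⁻¹ s⁻¹)
    acid set free + free base ⇌ salt of the base (K = 4.47 × 10⁵ M⁻¹, k = 0.180 M⁻¹ s⁻¹)
    electrophile + acid set free → side product (k = 0.00109 M⁻¹ s⁻¹)
    nucleophile + acid set free ⇌ protonated nucleophile, settled at all times (K = 39000 M⁻¹)

In the neighbour at 0.12 M, with the same equivalents and time, target reaches 75.2%, and the free charge, held as a guess, gives 28.5%. The computed neighbour has 100% reacted and a free share of 56.6%.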